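**Retrosynthetic overview**
1. The 1,2-dioxane is closed last by a 6-exo intramolecular oxa-Michael (peroxy-Michael) addition of the C6 tertiary hydroperoxide to an (E)-2-methyl-2-enoate; C2 and C3 arise here, C6 is set earlier.
2. The hydroperoxy enoate comes from a Wittig reaction on a 1,2-dioxan-3-ol, itself made by one-carbon homologation of a 3-hydroperoxy alkanol obtained by invertive H2O2 opening of an enantioenriched 2,2-disubstituted oxetane.
3. The oxetane–enone skeleton is cut at C8–C9 (B-alkyl Suzuki coupling) into (R)-2-ethenyl-2-methyloxetane (from Sharpless epoxidation of an enynol) and an (E)-chloroalkene carrying the cyclohexenone.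
4. The chloroalkene–cyclohexenone is cut at C12–C13 (Stork–Danheiser addition) into a carboalumination-derived homoallyl iodide and 3-ethoxy-2,6,6-trimethylcyclohexenone.
5. Ring order: cyclohexenone (bought as the dione, unmasked in the Stork–Danheiser step), then the temporary oxetane, then the 1,2-dioxan-3-ol lactol, finally the 1,2-dioxane by the Michael closure.

Assumption: target carbons are called C1 (ester C=O) to C12 along the chain, so the peroxide carbons are C3 and C6; (E)-3-methylpent-2-en-4-yn-1-ol is bought as the pure E isomer.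

**Step 1**
Reactants: 1 2-methylcyclohexane-1,3-dione
Product: 2 3-ethoxy-2-methylcyclohex-2-en-1-one
Conditions: EtOH, p-TsOH (cat.), toluene, reflux, Dean–Stark
Reagents that add atoms: ethanol CCO
Why: Acid-catalysed O-alkylation of the enolised 1,3-diketone (vinylogous esterification), driven by azeotropic removal of water.

**Step 2**
Reactants: 2 3-ethoxy-2-methylcyclohex-2-en-1-one
Product: 4 3-ethoxy-2,6-dimethylcyclohex-2-en-1-one (racemic), via lithium dienolate 3 (not isolated)
Conditions: LiN(iPr)2, THF, −78 °C; MeI, −78 → 0 °C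
Reagents that add atoms: iodomethane CI
Why: Stork–Danheiser kinetic deprotonation at the only enolisable α′ carbon and SN2 methylation; the new stereocentre is racemic and is erased in step 3.

**Step 3**
Reactants: 4 3-ethoxy-2,6-dimethylcyclohex-2-en-1-one
Product: 6 3-ethoxy-2,6,6-trimethylcyclohex-2-en-1-one, via lithium dienolate 5 (not isolated)
Conditions: LiN(iPr)2, THF, −78 °C; MeI, −78 → 0 °C
Reagents that add atoms: iodomethane CI
Why: Second Stork–Danheiser α′-alkylation installs the gem-dimethyl group next to the carbonyl that will later receive the side chain.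

**Step 4**
Reactants: 7 but-3-yn-1-ol
Product: 9 (E)-4-chloro-3-methylbut-3-en-1-ol, via alkenylalane 8 (not isolated)
Conditions: AlMe3 (3 equiv), Cp2ZrCl2 (0.25 equiv), CH2Cl2, 0 °C → rt; then N-chlorosuccinimide, THF, −30 → 0 °C
Reagents that add atoms: trimethylaluminium C[Al](C)C; N-chlorosuccinimide O=C1CCC(=O)N1Cl
Why: Negishi zirconium-catalysed syn-carboalumination puts Me on the internal and Al on the terminal carbon, and chlorodealumination with retention fixes the E geometry of the later C9=C10 alkene.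

**Step 5**
Reactants: 9 (E)-4-chloro-3-methylbut-3-en-1-ol
Product: 10 (E)-1-chloro-4-iodo-2-methylbut-1-ene
Conditions: I2, PPh3, imidazole, CH2Cl2, 0 °C → rt
Reagents that add atoms: iodine II
Why: Appel-type (Garegg–Samuelsson) iodination of the primary alcohol; the alkenyl chloride is inert.

**Step 6**
Reactants: 10 (E)-1-chloro-4-iodo-2-methylbut-1-ene; 6 3-ethoxy-2,6,6-trimethylcyclohex-2-en-1-one
Product: 13 3-[(E)-4-chloro-3-methylbut-3-en-1-yl]-2,4,4-trimethylcyclohex-2-en-1-one, via organolithium 11 (not isolated), via carbinolate adduct 12 (not isolated)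
Conditions: t-BuLi (2.1 equiv), Et2O–pentane, −78 °C; 6, THF, −78 → 0 °C; then 1 M HCl, THF, rt
Reagents that add atoms: water O
Why: Iodine–lithium exchange (far faster than any reaction of the alkenyl chloride), 1,2-addition to the vinylogous ester and acid-induced enol-ether hydrolysis/dehydration (Stork–Danheiser transposition) give the 3-alkyl-2,4,4-trimethylcyclohexenone with unambiguous regiochemistry.

**Step 7**
Reactants: 14 (E)-3-methylpent-2-en-4-yn-1-ol
Product: 15 [(2S,3S)-3-ethynyl-3-methyloxiran-2-yl]methanol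
Conditions: Ti(OiPr)4 (10 mol %), L-(+)-diethyl tartrate (12 mol %), t-BuOOH (2 equiv), 4 Å molecular sieves, CH2Cl2, −20 °C
Reagents that add atoms: tert-butyl hydroperoxide CC(C)(C)OO
Why: Katsuki–Sharpless asymmetric epoxidation; L-(+)-tartrate delivers oxygen to the face that gives the (2S,3S)-epoxide (same sense as for geraniol), which fixes the absolute configuration of the future C6.

**Step 8**
Reactants: 15 [(2S,3S)-3-ethynyl-3-methyloxiran-2-yl]methanol
Product: 16 (3R)-3-methylpent-4-yne-1,3-diol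
Conditions: NaAlH2(OCH2CH2OMe)2, THF, −20 → 0 °C
Reagents that add atoms: none
Why: The alkoxy-aluminate delivers hydride intramolecularly to C2 of the 2,3-epoxy alcohol (regioselective reductive opening to the 1,3-diol), leaving the tertiary C–O bond and its configuration untouched.

**Step 9**
Reactants: 16 (3R)-3-methylpent-4-yne-1,3-diol
Product: 17 (3R)-3-methylpent-4-ene-1,3-diol
Conditions: H2 (1 atm), Pd/CaCO3 poisoned with Pb(OAc)2, quinoline, EtOAc, rt
Reagents that add atoms: none
Why: Lindlar semihydrogenation of the terminal alkyne to the vinyl group; any alkene already formed by over-reduction in step 8 converges here.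

**Step 10**
Reactants: 17 (3R)-3-methylpent-4-ene-1,3-diol
Product: 18 (3R)-3-hydroxy-3-methylpent-4-en-1-yl 4-methylbenzenesulfonate
Conditions: TsCl (1.05 equiv), Et3N, DMAP (cat.), CH2Cl2, 0 °C
Reagents that add atoms: 4-methylbenzenesulfonyl chloride Cc1ccc(cc1)S(Cl)(=O)=O
Why: Selective sulfonylation of the primary over the tertiary hydroxyl.

**Step 11**
Reactants: 18 (3R)-3-hydroxy-3-methylpent-4-en-1-yl 4-methylbenzenesulfonate
Product: 19 (2R)-2-ethenyl-2-methyloxetane
Conditions: NaH, THF, 0 → 40 °C; distilled and used as a THF solution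
Reagents that add atoms: none
Why: Intramolecular Williamson etherification (4-exo-tet) of the tertiary alkoxide on the primary tosylate, with retention at the stereocentre because its C–O bond is not broken.

**Step 12**
Reactants: 19 (2R)-2-ethenyl-2-methyloxetane; 13 3-[(E)-4-chloro-3-methylbut-3-en-1-yl]-2,4,4-trimethylcyclohex-2-en-1-one
Product: 21 2,4,4-trimethyl-3-{(3E)-3-methyl-6-[(2S)-2-methyloxetan-2-yl]hex-3-en-1-yl}cyclohex-2-en-1-one, via alkylborane 20 (not isolated)
Conditions: 9-BBN, THF, 0 °C → rt; then 13, Pd(OAc)2 (5 mol %), SPhos (10 mol %), K3PO4 (3 M aq), THF, 60 °C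
Reagents that add atoms: none
Why: Anti-Markovnikov hydroboration of the vinyl group and B-alkyl Suzuki–Miyaura coupling with the alkenyl chloride form C8–C9 with retention of the E geometry; the stereocentre is not involved (its descriptor becomes S only through the priority rules).

**Step 13**
Reactants: 21 2,4,4-trimethyl-3-{(3E)-3-methyl-6-[(2S)-2-methyloxetan-2-yl]hex-3-en-1-yl}cyclohex-2-en-1-one
Product: 22 3-[(3E,7R)-7-hydroperoxy-9-hydroxy-3,7-dimethylnon-3-en-1-yl]-2,4,4-trimethylcyclohex-2-en-1-one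
Conditions: H2O2 (anhydrous, ca. 2 M in Et2O, 10 equiv), Me3SiOTf (0.2 equiv), Et2O, −78 → −20 °C; NaHCO3 quench
Reagents that add atoms: hydrogen peroxide OO
Why: Lewis-acid-activated perhydrolysis of the 2,2-dialkyloxetane, in which H2O2 attacks the tertiary carbon opposite to the departing oxygen (borderline SN2 through a tight ion pair), so C6 is set as R by inversion of the S oxetane carbon.

**Step 14**
Reactants: 22 3-[(3E,7R)-7-hydroperoxy-9-hydroxy-3,7-dimethylnon-3-en-1-yl]-2,4,4-trimethylcyclohex-2-en-1-one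
Product: 23 3-[(3E,7R)-9-hydroxy-7-[(2-methoxypropan-2-yl)peroxy]-3,7-dimethylnon-3-en-1-yl]-2,4,4-trimethylcyclohex-2-en-1-one
Conditions: 2-methoxypropene (1.2 equiv), PPTS (5 mol %), CH2Cl2, −20 °C; Et3N quench
Reagents that add atoms: 2-methoxypropene COC(C)=C
Why: Peroxyketal protection: the hydroperoxide (α-effect nucleophile) adds to the oxocarbenium ion faster than the primary alcohol and the peroxyketal is much less acid-labile than an O-alkyl ketal, so any bis-ketal can be cut back with PPTS/MeOH at 0 °C.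

**Step 15**
Reactants: 23 3-[(3E,7R)-9-hydroxy-7-[(2-methoxypropan-2-yl)peroxy]-3,7-dimethylnon-3-en-1-yl]-2,4,4-trimethylcyclohex-2-en-1-one
Product: 24 (3R,6E)-3-[(2-methoxypropan-2-yl)peroxy]-3,7-dimethyl-9-(2,6,6-trimethyl-3-oxocyclohex-1-en-1-yl)non-6-enal
Conditions: Dess–Martin periodinane, NaHCO3, CH2Cl2, 0 °C; used crude
Reagents that add atoms: none
Why: Buffered Dess–Martin oxidation gives the aldehyde under non-basic, non-reducing conditions that spare the peroxyketal, the enone and the alkene.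

**Step 16**
Reactants: 24 (3R,6E)-3-[(2-methoxypropan-2-yl)peroxy]-3,7-dimethyl-9-(2,6,6-trimethyl-3-oxocyclohex-1-en-1-yl)non-6-enal
Product: 27 3-{(3E)-6-[(3R)-6-hydroxy-3-methyl-1,2-dioxan-3-yl]-3-methylhex-3-en-1-yl}-2,4,4-trimethylcyclohex-2-en-1-one (anomer mixture), via enol ether 25 (not isolated), via hydroperoxy aldehyde 26 (not isolated)
Conditions: MeOCH2PPh3Cl, KN(SiMe3)2, THF, −78 °C; 24, −78 → 0 °C; then 1 M HCl, THF, 0 °C → rt
Reagents that add atoms: (methoxymethyl)triphenylphosphonium chloride [Cl-].COC[P+](c1ccccc1)(c1ccccc1)c1ccccc1; water O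
Why: Wittig methoxymethylenation adds C3, and aqueous acid hydrolyses both the enol ether and the peroxyketal so that the freed hydroperoxide closes on the new aldehyde as the six-membered peroxy-hemiacetal (the anomeric centre is lost again in step 17).

**Step 17**
Reactants: 27 3-{(3E)-6-[(3R)-6-hydroxy-3-methyl-1,2-dioxan-3-yl]-3-methylhex-3-en-1-yl}-2,4,4-trimethylcyclohex-2-en-1-one
Product: 29 methyl (2S)-2-{(3S,6R)-6-methyl-6-[(3E)-4-methyl-6-(2,6,6-trimethyl-3-oxocyclohex-1-en-1-yl)hex-3-en-1-yl]-1,2-dioxan-3-yl}propanoate, via hydroperoxy enoate 28 (not isolated)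
Conditions: Ph3P=C(Me)CO2Me (1.5 equiv), toluene, 40 °C; then Et2NH (0.5 equiv), CF3CH2OH, rt; preparative HPLC
Reagents that add atoms: methyl 2-(triphenylphosphoranylidene)propanoate COC(=O)C(C)=P(c1ccccc1)(c1ccccc1)c1ccccc1
Why: E-selective Wittig olefination of the open-chain aldehyde tautomer, then amine-promoted 6-exo-trig intramolecular oxa-Michael (peroxy-Michael) addition closes the 1,2-dioxane; C3 forms in a chair transition state on either face and C2 by protonation of the ester enol, so substrate control is weak and the (2S,3S,6R) isomer is separated from its three diastereomers, C6 being fixed since step 13.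

**Compound list**
1 | 2-methylcyclohexane-1,3-dione | CC1C(=O)CCCC1=O | starting material
2 | 3-ethoxy-2-methylcyclohex-2-en-1-one | CCOC1=C(C)C(=O)CCC1 | intermediate
3 | lithium 5-ethoxy-6-methylcyclohexa-1,5-dien-1-olate (kinetic dienolate of 2) | CCOC1=C(C)C(O[Li])=CCC1 | intermediate
4 | 3-ethoxy-2,6-dimethylcyclohex-2-en-1-one (racemic) | CCOC1=C(C)C(=O)C(C)CC1 | intermediate
5 | lithium 5-ethoxy-2,6-dimethylcyclohexa-1,5-dien-1-olate (kinetic dienolate of 4) | CCOC1=C(C)C(O[Li])=C(C)CC1 | intermediate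
6 | 3-ethoxy-2,6,6-trimethylcyclohex-2-en-1-one | CCOC1=C(C)C(=O)C(C)(C)CC1 | intermediate
7 | but-3-yn-1-ol | C#CCCO | starting material
8 | [(E)-4-(dimethylalumanyloxy)-2-methylbut-1-en-1-yl]dimethylalumane | C[Al](C)/C=C(\C)CCO[Al](C)C | intermediate
9 | (E)-4-chloro-3-methylbut-3-en-1-ol | Cl/C=C(\C)CCO | intermediate
10 | (E)-1-chloro-4-iodo-2-methylbut-1-ene | Cl/C=C(\C)CCI | intermediate
11 | [(E)-4-chloro-3-methylbut-3-en-1-yl]lithium | Cl/C=C(\C)CC[Li] | intermediate
12 | lithium 1-[(E)-4-chloro-3-methylbut-3-en-1-yl]-3-ethoxy-2,6,6-trimethylcyclohex-2-en-1-olate (racemic) | CCOC1=C(C)C(O[Li])(CC/C(C)=C/Cl)C(C)(C)CC1 | intermediate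
13 | 3-[(E)-4-chloro-3-methylbut-3-en-1-yl]-2,4,4-trimethylcyclohex-2-en-1-one | Cl/C=C(\C)CCC1=C(C)C(=O)CCC1(C)C | intermediate
14 | (E)-3-methylpent-2-en-4-yn-1-ol | C#C/C(C)=C/CO | starting material
15 | [(2S,3S)-3-ethynyl-3-methyloxiran-2-yl]methanol | OC[C@@H]1O[C@@]1(C)C#C | intermediate
16 | (3R)-3-methylpent-4-yne-1,3-diol | OCC[C@](O)(C)C#C | intermediate
17 | (3R)-3-methylpent-4-ene-1,3-diol | OCC[C@](O)(C)C=C | intermediate
18 | (3R)-3-hydroxy-3-methylpent-4-en-1-yl 4-methylbenzenesulfonate | Cc1ccc(cc1)S(=O)(=O)OCC[C@](O)(C)C=C | intermediate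
19 | (2R)-2-ethenyl-2-methyloxetane | C=C[C@@]1(C)CCO1 | intermediate
20 | 9-{2-[(2S)-2-methyloxetan-2-yl]ethyl}-9-borabicyclo[3.3.1]nonane | C[C@]1(CCB2C3CCCC2CCC3)CCO1 | intermediate
21 | 2,4,4-trimethyl-3-{(3E)-3-methyl-6-[(2S)-2-methyloxetan-2-yl]hex-3-en-1-yl}cyclohex-2-en-1-one | C[C@]1(CC/C=C(\C)CCC2=C(C)C(=O)CCC2(C)C)CCO1 | intermediate
22 | 3-[(3E,7R)-7-hydroperoxy-9-hydroxy-3,7-dimethylnon-3-en-1-yl]-2,4,4-trimethylcyclohex-2-en-1-one | C[C@@](OO)(CC/C=C(\C)CCC1=C(C)C(=O)CCC1(C)C)CCO | intermediate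
23 | 3-[(3E,7R)-9-hydroxy-7-[(2-methoxypropan-2-yl)peroxy]-3,7-dimethylnon-3-en-1-yl]-2,4,4-trimethylcyclohex-2-en-1-one | C[C@@](OOC(C)(C)OC)(CC/C=C(\C)CCC1=C(C)C(=O)CCC1(C)C)CCO | intermediate
24 | (3R,6E)-3-[(2-methoxypropan-2-yl)peroxy]-3,7-dimethyl-9-(2,6,6-trimethyl-3-oxocyclohex-1-en-1-yl)non-6-enal | C[C@@](OOC(C)(C)OC)(CC/C=C(\C)CCC1=C(C)C(=O)CCC1(C)C)CC=O | intermediate
25 | 3-[(3E,7R)-10-methoxy-7-[(2-methoxypropan-2-yl)peroxy]-3,7-dimethyldeca-3,9-dien-1-yl]-2,4,4-trimethylcyclohex-2-en-1-one (E/Z mixture at the enol ether) | C[C@@](OOC(C)(C)OC)(CC/C=C(\C)CCC1=C(C)C(=O)CCC1(C)C)CC=COC | intermediate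
26 | (4R,7E)-4-hydroperoxy-4,8-dimethyl-10-(2,6,6-trimethyl-3-oxocyclohex-1-en-1-yl)dec-7-enal | C[C@@](OO)(CC/C=C(\C)CCC1=C(C)C(=O)CCC1(C)C)CCC=O | intermediate
27 | 3-{(3E)-6-[(3R)-6-hydroxy-3-methyl-1,2-dioxan-3-yl]-3-methylhex-3-en-1-yl}-2,4,4-trimethylcyclohex-2-en-1-one (anomer mixture) | C[C@@]1(CC/C=C(\C)CCC2=C(C)C(=O)CCC2(C)C)CCC(O)OO1 | intermediate
28 | methyl (2E,6R,9E)-6-hydroperoxy-2,6,10-trimethyl-12-(2,6,6-trimethyl-3-oxocyclohex-1-en-1-yl)dodeca-2,9-dienoate | COC(=O)/C(C)=C/CC[C@](C)(OO)CC/C=C(\C)CCC1=C(C)C(=O)CCC1(C)C | intermediate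
29 | methyl (2S)-2-{(3S,6R)-6-methyl-6-[(3E)-4-methyl-6-(2,6,6-trimethyl-3-oxocyclohex-1-en-1-yl)hex-3-en-1-yl]-1,2-dioxan-3-yl}propanoate | COC(=O)[C@@H](C)[C@@H]1CC[C@@](C)(CC/C=C(\C)CCC2=C(C)C(=O)CCC2(C)C)OO1 | target

**Totals**
Total step count: 17.
Longest linear sequence: 11 steps (14 → 29, steps 7 to 17). The ring branch (steps 1–3, 6) and the butynol branch (steps 4, 5) run in parallel.

**Three steps most likely to fail, each with a fallback**

Step 13 (oxetane perhydrolysis). The danger is loss of stereochemical fidelity at the tertiary carbon, or no opening without more ionising conditions. The fallback sets out from 21 and returns at 27, and secures C6 by resolution instead of stereospecific substitution. Compound 21 is opened under whatever conditions work (for example 50% H2O2 with catalytic H2SO4) to scalemic 22. This is ketalised at the hydroperoxide with (1R,2S)-2-phenylcyclohexyl isopropenyl ether (PPTS, CH2Cl2) in place of 2-methoxypropene, giving the phenylcyclohexyl perketal alcohol F1 as two diastereomers separable by HPLC. The (7R) isomer is oxidised with Dess–Martin periodinane to the perketal aldehyde F2, homologated with Ph3P=CHOMe to the perketal enol ether F3, and hydrolysed with 1 M HCl to 27.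

Step 16 (methoxymethylenation of a β-peroxy aldehyde). The basic ylide may eliminate the β-peroxy group or enolise 24. The fallback sets out from 24 and returns at 28, bringing in C1–C3 in one olefination. Compound 24 is treated at −78 °C with the ylide-carboxylate made from (2-carboxypropyl)triphenylphosphonium bromide and NaN(SiMe3)2 (2 equiv) to give the β,γ-unsaturated acid F4, which Me3SiCHN2 converts into the β,γ-unsaturated methyl ester F5. PPTS in MeOH removes the peroxyketal to give the hydroperoxy β,γ-unsaturated ester F6. DBU in CF3CH2OH then moves the double bond into conjugation, giving 28 (with some 2Z isomer), which closes to 29 by the same peroxy-Michael addition as in step 17.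

Step 17 (peroxy-Michael closure). The methyl enoate may give too little of the (2S,3S,6R) isomer. The fallback sets out from 27 and returns at 29, running the closure on a chiral imide. Compound 27 is olefinated with the phosphorane prepared from 4-benzyl-3-(2-bromopropanoyl)-1,3-oxazolidin-2-one (with the auxiliary enantiomer that leads to the 2S,3S,6R isomer) to give the hydroperoxy enoyl oxazolidinone F7. The more electrophilic imide cyclises under the same Et2NH/CF3CH2OH conditions, and the auxiliary biases both the attack at C3 and the protonation at C2, giving the dioxane imide F8. Methanolysis catalysed by Sm(OTf)3 then gives 29.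

**Further compounds**
F1 | step 13 | 3-[(3E,7R)-9-hydroxy-3,7-dimethyl-7-({2-[(1R,2S)-2-phenylcyclohexyl]oxypropan-2-yl}peroxy)non-3-en-1-yl]-2,4,4-trimethylcyclohex-2-en-1-one | C[C@@](OOC(C)(C)O[C@@H]1CCCC[C@H]1c1ccccc1)(CC/C=C(\C)CCC1=C(C)C(=O)CCC1(C)C)CCO
F2 | step 13 | (3R,6E)-3,7-dimethyl-3-({2-[(1R,2S)-2-phenylcyclohexyl]oxypropan-2-yl}peroxy)-9-(2,6,6-trimethyl-3-oxocyclohex-1-en-1-yl)non-6-enal | C[C@@](OOC(C)(C)O[C@@H]1CCCC[C@H]1c1ccccc1)(CC/C=C(\C)CCC1=C(C)C(=O)CCC1(C)C)CC=O
F3 | step 13 | 3-[(3E,7R)-10-methoxy-3,7-dimethyl-7-({2-[(1R,2S)-2-phenylcyclohexyl]oxypropan-2-yl}peroxy)deca-3,9-dien-1-yl]-2,4,4-trimethylcyclohex-2-en-1-one (E/Z mixture at the enol ether) | C[C@@](OOC(C)(C)O[C@@H]1CCCC[C@H]1c1ccccc1)(CC/C=C(\C)CCC1=C(C)C(=O)CCC1(C)C)CC=COC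
F4 | step 16 | (3Z,6R,9E)-6-[(2-methoxypropan-2-yl)peroxy]-2,6,10-trimethyl-12-(2,6,6-trimethyl-3-oxocyclohex-1-en-1-yl)dodeca-3,9-dienoic acid (C2 epimer mixture) | C[C@@](OOC(C)(C)OC)(CC/C=C(\C)CCC1=C(C)C(=O)CCC1(C)C)C/C=C\C(C)C(O)=O
F5 | step 16 | methyl (3Z,6R,9E)-6-[(2-methoxypropan-2-yl)peroxy]-2,6,10-trimethyl-12-(2,6,6-trimethyl-3-oxocyclohex-1-en-1-yl)dodeca-3,9-dienoate (C2 epimer mixture) | C[C@@](OOC(C)(C)OC)(CC/C=C(\C)CCC1=C(C)C(=O)CCC1(C)C)C/C=C\C(C)C(=O)OC
F6 | step 16 | methyl (3Z,6R,9E)-6-hydroperoxy-2,6,10-trimethyl-12-(2,6,6-trimethyl-3-oxocyclohex-1-en-1-yl)dodeca-3,9-dienoate (C2 epimer mixture) | C[C@@](OO)(CC/C=C(\C)CCC1=C(C)C(=O)CCC1(C)C)C/C=C\C(C)C(=O)OC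
F7 | step 17 | 4-benzyl-3-[(2E,6R,9E)-6-hydroperoxy-2,6,10-trimethyl-12-(2,6,6-trimethyl-3-oxocyclohex-1-en-1-yl)dodeca-2,9-dienoyl]-1,3-oxazolidin-2-one (auxiliary stereochemistry not shown here or in F8) | O=C1OCC(Cc2ccccc2)N1C(=O)/C(C)=C/CC[C@](C)(OO)CC/C=C(\C)CCC1=C(C)C(=O)CCC1(C)C
F8 | step 17 | 4-benzyl-3-[(2S)-2-{(3S,6R)-6-methyl-6-[(3E)-4-methyl-6-(2,6,6-trimethyl-3-oxocyclohex-1-en-1-yl)hex-3-en-1-yl]-1,2-dioxan-3-yl}propanoyl]-1,3-oxazolidin-2-one | O=C1OCC(Cc2ccccc2)N1C(=O)[C@@H](C)[C@@H]1CC[C@@](C)(CC/C=C(\C)CCC2=C(C)C(=O)CCC2(C)C)OO1
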